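**Plan**

- Retrosynthesis cuts, in this order: the carbinol–alkenyl C–C bond between the two rings (ring A aldehyde + ring B alkenyl iodide); in ring A the bond from the ring CH= to the quaternary CMe2 carbon; in ring B the C–CH3 bond of the tertiary carbinol and the C–Br bond.
- Enabling feature: in ring A the CMe2 carbon and the carbon bearing the exocyclic =CH2 are both bonded to the stereogenic ring CH. These three carbons can be folded into a gem-dimethylcyclopropane whose quaternary carbon carries CH2–OMs and a (Z)-Me3Si–CH=CH–CH2 arm; ionisation opens the three-membered ring to the =CH2 group plus a tertiary cation at CMe2, which the vinylsilane captures (ring expansion from 3 to 6).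
- Forward: tetrasubstituted allylic diazoacetate → cyclopropane-fused lactone (temporary ring) → diol → ring A by the cation cascade; ring B is made separately from a 4-substituted cyclohexanone that already carries the (E)-alkenyl iodide; the two are joined last by a Nozaki–Hiyama–Kishi coupling.
- Stereochemistry: ring A CH from the Rh-catalysed enantioselective cyclopropanation (the second cyclopropane stereocentre is erased in the key step); carbinol from Felkin–Anh addition; E-alkene from Zr-catalysed carboalumination; ring B from chiral lithium amide desymmetrisation, α-bromide equilibration and methyl addition anti to Br.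

Key step: step 9

Assumption: the sense of induction of Rh2(4R-MPPIM)4 on the tetrasubstituted allylic diazoacetate and of the (R,R)-lithium amide on the 4-substituted cyclohexanone is taken to follow that of the simplest members of each class (the prenyl ester and 4-tert-butylcyclohexanone); were either reversed, the antipodal catalyst or amide would be used.

**Route**

Step 1
Reactants: 1 triethyl phosphonoacetate; 2 3-bromo-1-(trimethylsilyl)prop-1-yne
Product: 3 ethyl 2-(diethoxyphosphoryl)-5-(trimethylsilyl)pent-4-ynoate (racemic)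
Conditions: NaH, THF, 0 °C → rt
Reagents that add atoms: none
Why: SN2 C-alkylation of the sodium phosphonoacetate carbanion with the propargylic bromide should install the silylalkyne arm, the Me3Si group disfavouring the SN2′ (allene) pathway.

Step 2
Reactants: 3 ethyl 2-(diethoxyphosphoryl)-5-(trimethylsilyl)pent-4-ynoate
Product: 4 ethyl 3-methyl-2-[3-(trimethylsilyl)prop-2-yn-1-yl]but-2-enoate
Conditions: NaH, THF, 0 °C; acetone (excess), reflux
Reagents that add atoms: acetone, CC(C)=O
Why: Horner–Wadsworth–Emmons olefination with acetone should give the tetrasubstituted enoate, and since both new alkene substituents are methyl no E/Z question arises.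

Step 3
Reactants: 4 ethyl 3-methyl-2-[3-(trimethylsilyl)prop-2-yn-1-yl]but-2-enoate
Product: 5 3-methyl-2-[3-(trimethylsilyl)prop-2-yn-1-yl]but-2-en-1-ol
Conditions: iBu2AlH, CH2Cl2, −78 → 0 °C; aq. potassium sodium tartrate work-up
Reagents that add atoms: none
Why: DIBAL-H 1,2-reduction of the hindered enoate should give the allylic alcohol without touching the silylalkyne.

Step 4
Reactants: 5 3-methyl-2-[3-(trimethylsilyl)prop-2-yn-1-yl]but-2-en-1-ol
Product: 7 3-methyl-2-[3-(trimethylsilyl)prop-2-yn-1-yl]but-2-en-1-yl diazoacetate, via bromoacetate ester 6 (not isolated)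
Conditions: BrCH2COBr, NaHCO3, MeCN, 0 °C; then TsNHNHTs, DBU, THF, 0 °C
Reagents that add atoms: bromoacetyl bromide, BrCC(Br)=O; N,N'-ditosylhydrazine, Cc1ccc(cc1)S(=O)(=O)NNS(=O)(=O)c1ccc(C)cc1
Why: O-acylation followed by the N,N'-ditosylhydrazine diazo synthesis (bromide displacement, then two sulfinate eliminations) should convert the alcohol into its diazoacetate under mild base.

Step 5
Reactants: 7 3-methyl-2-[3-(trimethylsilyl)prop-2-yn-1-yl]but-2-en-1-yl diazoacetate
Product: 8 (1S,5S)-6,6-dimethyl-5-[3-(trimethylsilyl)prop-2-yn-1-yl]-3-oxabicyclo[3.1.0]hexan-2-one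
Conditions: dirhodium tetrakis[methyl (4R)-2-oxo-1-(3-phenylpropanoyl)imidazolidine-4-carboxylate], Rh2(4R-MPPIM)4 (1 mol%), CH2Cl2, reflux, slow addition of 7
Reagents that add atoms: none
Why: Rh-carboxamidate-catalysed intramolecular cyclopropanation of the allylic diazoacetate should give the necessarily cis-fused cyclopropane lactone, the chiral ligand sphere selecting the alkene face so that the ring CH stereocentre (the only one that survives to the target) is set together with the quaternary one.

Step 6
Reactants: 8 (1S,5S)-6,6-dimethyl-5-[3-(trimethylsilyl)prop-2-yn-1-yl]-3-oxabicyclo[3.1.0]hexan-2-one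
Product: 9 (1S,5S)-6,6-dimethyl-5-[(2Z)-3-(trimethylsilyl)prop-2-en-1-yl]-3-oxabicyclo[3.1.0]hexan-2-one
Conditions: H2 (1 atm), Pd/CaCO3 poisoned with Pb(OAc)2 (Lindlar catalyst), quinoline, EtOAc, rt
Reagents that add atoms: none
Why: Lindlar semi-hydrogenation (syn addition of H2) of the silylalkyne should give the (Z)-vinylsilane that the key step needs, with lactone and cyclopropane inert.

Step 7
Reactants: 9 (1S,5S)-6,6-dimethyl-5-[(2Z)-3-(trimethylsilyl)prop-2-en-1-yl]-3-oxabicyclo[3.1.0]hexan-2-one
Product: 10 {(1S,3S)-2,2-dimethyl-1-[(2Z)-3-(trimethylsilyl)prop-2-en-1-yl]cyclopropane-1,3-diyl}dimethanol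
Conditions: LiAlH4, THF, 0 °C; basic work-up
Reagents that add atoms: none
Why: Hydride reduction of the lactone should open the temporary ring to the cis-diol without affecting the vinylsilane.

Step 8
Reactants: 10 {(1S,3S)-2,2-dimethyl-1-[(2Z)-3-(trimethylsilyl)prop-2-en-1-yl]cyclopropane-1,3-diyl}dimethanol
Product: 11 {(1S,3S)-3-({[tert-butyl(diphenyl)silyl]oxy}methyl)-2,2-dimethyl-1-[(2Z)-3-(trimethylsilyl)prop-2-en-1-yl]cyclopropyl}methanol
Conditions: TBDPSCl (1.0 equiv), imidazole, CH2Cl2, −20 °C
Reagents that add atoms: tert-butyl(chloro)diphenylsilane, CC(C)(C)[Si](Cl)(c1ccccc1)c1ccccc1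
Why: Kinetic monosilylation should select the hydroxymethyl on the CH ring carbon over the neopentylic one on the quaternary carbon, which stays free as the future leaving group.

Step 9
Reactants: 11 {(1S,3S)-3-({[tert-butyl(diphenyl)silyl]oxy}methyl)-2,2-dimethyl-1-[(2Z)-3-(trimethylsilyl)prop-2-en-1-yl]cyclopropyl}methanol
Product: 13 tert-butyl{[(1R)-2,2-dimethyl-6-methylidenecyclohex-3-en-1-yl]methoxy}diphenylsilane, via cyclopropylmethyl mesylate 12 (not isolated)
Conditions: Ms2O, 2,6-lutidine, CH2Cl2, −78 °C; then (CF3)2CHOH (HFIP), −40 → 0 °C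
Reagents that add atoms: none
Why: Proposed new method: the primary mesylate on the quaternary cyclopropane carbon should ionise in the fluorinated alcohol, the cyclopropylcarbinyl cation opening at its bond to the CMe2 carbon to give the tertiary homoallylic cation and at the same time the exocyclic methylene of ring A; the cation is then captured at the silicon-bearing carbon of the (Z)-vinylsilane and the β-silyl cation loses Me3Si, which leaves the ring C=C between the two former vinylsilane carbons. The closest known reaction types are the Julia cyclopropylcarbinyl-to-homoallyl rearrangement and the vinylsilane-terminated cation–olefin cyclisation, coupled here in one operation. Ring A closes in the 6-endo-trig mode at the vinylsilane, the 5-exo alternative being disfavoured because it would place the charge α to silicon. No new stereocentre is formed: the ring CH stereocentre is carried over unchanged from the cyclopropane, and the quaternary cyclopropane centre becomes sp2, so its configuration is irrelevant. The step needs cleavage of the cyclopropane bond to CMe2 (secured by the gem-dimethyl group, which makes that cation tertiary, whereas the other mode would give a secondary cation β to oxygen), ipso-endo attack (secured by the β-silicon effect and by the Z geometry, which rotates the C–Si bond into alignment with the empty orbital as the ring forms) and cyclisation faster than proton loss (favoured by the buffered, ionising, non-nucleophilic medium and the bulky silyl ether, a poor internal nucleophile).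

Step 10
Reactants: 13 tert-butyl{[(1R)-2,2-dimethyl-6-methylidenecyclohex-3-en-1-yl]methoxy}diphenylsilane
Product: 14 [(1R)-2,2-dimethyl-6-methylidenecyclohex-3-en-1-yl]methanol
Conditions: Bu4NF, THF, 0 °C → rt
Reagents that add atoms: none
Why: Fluoride-mediated desilylation should free the primary alcohol without acid, so that the skipped diene and the exocyclic alkene do not migrate.

Step 11
Reactants: 14 [(1R)-2,2-dimethyl-6-methylidenecyclohex-3-en-1-yl]methanol
Product: 15 (1R)-2,2-dimethyl-6-methylidenecyclohex-3-ene-1-carbaldehyde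
Conditions: Dess–Martin periodinane, NaHCO3, CH2Cl2, 0 °C; crude product used at once
Reagents that add atoms: none
Why: Buffered Dess–Martin oxidation should give the β,γ-unsaturated aldehyde under non-basic conditions that preserve the α-stereocentre and the alkene positions.

Step 12
Reactants: 16 1,4-dioxaspiro[4.5]decane-8-carbaldehyde
Product: 17 8-ethynyl-1,4-dioxaspiro[4.5]decane
Conditions: dimethyl (1-diazo-2-oxopropyl)phosphonate, K2CO3, MeOH, 0 °C → rt
Reagents that add atoms: dimethyl (1-diazo-2-oxopropyl)phosphonate, COP(=O)(OC)C(=[N+]=[N-])C(C)=O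
Why: Ohira–Bestmann (Seyferth–Gilbert) homologation should convert the aldehyde into the terminal alkyne under mild base.

Step 13
Reactants: 17 8-ethynyl-1,4-dioxaspiro[4.5]decane
Product: 19 8-[(1E)-1-iodoprop-1-en-2-yl]-1,4-dioxaspiro[4.5]decane, via alkenylalane 18 (not isolated)
Conditions: Me3Al, Cp2ZrCl2 (0.2 equiv), CH2Cl2, 0 °C → rt; then I2, THF, −30 °C
Reagents that add atoms: trimethylaluminium, C[Al](C)C; iodine, II
Why: Zr-catalysed carboalumination (syn addition of Me–Al across the alkyne, methyl to the internal carbon) followed by iodinolysis with retention should give the (E)-trisubstituted alkenyl iodide.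

Step 14
Reactants: 19 8-[(1E)-1-iodoprop-1-en-2-yl]-1,4-dioxaspiro[4.5]decane
Product: 20 4-[(1E)-1-iodoprop-1-en-2-yl]cyclohexan-1-one
Conditions: 1 M aq. HCl, THF, rt
Reagents that add atoms: water, O
Why: Acid-catalysed ketal hydrolysis should unmask the symmetrical 4-substituted cyclohexanone.

Step 15
Reactants: 20 4-[(1E)-1-iodoprop-1-en-2-yl]cyclohexan-1-one
Product: 21 trimethyl({(4S)-4-[(1E)-1-iodoprop-1-en-2-yl]cyclohex-1-en-1-yl}oxy)silane
Conditions: (R,R)-bis(1-phenylethyl)amine, nBuLi, LiCl, Me3SiCl, THF, −100 °C (in situ quench)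
Reagents that add atoms: chlorotrimethylsilane, C[Si](C)(C)Cl
Why: Enantioselective deprotonation with a C2-symmetric chiral lithium amide under in situ silyl quench should distinguish the two enantiotopic α-methylene groups and thereby create the ring stereocentre.

Step 16
Reactants: 21 trimethyl({(4S)-4-[(1E)-1-iodoprop-1-en-2-yl]cyclohex-1-en-1-yl}oxy)silane
Product: 23 (2S,4S)-2-bromo-4-[(1E)-1-iodoprop-1-en-2-yl]cyclohexan-1-one, via trans-bromoketone 22 (not isolated)
Conditions: NBS, THF, −78 °C; then LiBr (cat.), DMSO, rt (equilibration); chromatography, trans epimer re-equilibrated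
Reagents that add atoms: N-bromosuccinimide, BrN1C(=O)CCC1=O
Why: Electrophilic bromination of the enol silane is regiospecific for the enol carbon and should give the axial (trans) bromide first, which bromide-mediated epimerisation at the α-carbon equilibrates with the diequatorial cis epimer that is separated, the stereocentre from step 15 being untouched.

Step 17
Reactants: 23 (2S,4S)-2-bromo-4-[(1E)-1-iodoprop-1-en-2-yl]cyclohexan-1-one
Product: 24 (1R,2S,4S)-2-bromo-4-[(1E)-1-iodoprop-1-en-2-yl]-1-methylcyclohexan-1-ol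
Conditions: MeMgBr, CH2Cl2/Et2O, −78 °C; NH4Cl quench at −78 °C
Reagents that add atoms: methylmagnesium bromide, C[Mg]Br
Why: Grignard addition to the α-bromoketone should deliver methyl anti to bromine (chelate or polar Felkin–Anh/Cornforth control), giving the tertiary alcohol with OH axial and cis to the equatorial Br, an arrangement that cannot close to an epoxide.

Step 18
Reactants: 15 (1R)-2,2-dimethyl-6-methylidenecyclohex-3-ene-1-carbaldehyde; 24 (1R,2S,4S)-2-bromo-4-[(1E)-1-iodoprop-1-en-2-yl]-1-methylcyclohexan-1-ol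
Product: 25 (1R,2E)-3-[(1S,3S,4R)-3-bromo-4-hydroxy-4-methylcyclohexyl]-1-[(1R)-2,2-dimethyl-6-methylidenecyclohex-3-en-1-yl]but-2-en-1-ol (CNP0362245.1)
Conditions: CrCl2 (excess), NiCl2 (cat.), DMSO, rt
Reagents that add atoms: none
Why: Nozaki–Hiyama–Kishi coupling (Ni-catalysed alkenyl transfer to chromium, then addition to the aldehyde) should join the fragments with retention of the E geometry under neutral conditions that spare the secondary C–Br bond and the free tertiary OH, the Felkin–Anh approach anti to the quaternary CMe2 carbon setting the (R)-carbinol.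

**Compound list**

1 | triethyl phosphonoacetate | CCOC(=O)CP(=O)(OCC)OCC | starting material
2 | 3-bromo-1-(trimethylsilyl)prop-1-yne | C[Si](C)(C)C#CCBr | starting material
3 | ethyl 2-(diethoxyphosphoryl)-5-(trimethylsilyl)pent-4-ynoate (racemic) | CCOC(=O)C(CC#C[Si](C)(C)C)P(=O)(OCC)OCC | intermediate
4 | ethyl 3-methyl-2-[3-(trimethylsilyl)prop-2-yn-1-yl]but-2-enoate | CCOC(=O)C(CC#C[Si](C)(C)C)=C(C)C | intermediate
5 | 3-methyl-2-[3-(trimethylsilyl)prop-2-yn-1-yl]but-2-en-1-ol | OCC(CC#C[Si](C)(C)C)=C(C)C | intermediate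
6 | 3-methyl-2-[3-(trimethylsilyl)prop-2-yn-1-yl]but-2-en-1-yl bromoacetate | BrCC(=O)OCC(CC#C[Si](C)(C)C)=C(C)C | intermediate
7 | 3-methyl-2-[3-(trimethylsilyl)prop-2-yn-1-yl]but-2-en-1-yl diazoacetate | [N-]=[N+]=CC(=O)OCC(CC#C[Si](C)(C)C)=C(C)C | intermediate
8 | (1S,5S)-6,6-dimethyl-5-[3-(trimethylsilyl)prop-2-yn-1-yl]-3-oxabicyclo[3.1.0]hexan-2-one | O=C1OC[C@@]2(CC#C[Si](C)(C)C)[C@@H]1C2(C)C | intermediate
9 | (1S,5S)-6,6-dimethyl-5-[(2Z)-3-(trimethylsilyl)prop-2-en-1-yl]-3-oxabicyclo[3.1.0]hexan-2-one | O=C1OC[C@@]2(C/C=C\[Si](C)(C)C)[C@@H]1C2(C)C | intermediate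
10 | {(1S,3S)-2,2-dimethyl-1-[(2Z)-3-(trimethylsilyl)prop-2-en-1-yl]cyclopropane-1,3-diyl}dimethanol | OC[C@@]1(C/C=C\[Si](C)(C)C)[C@@H](CO)C1(C)C | intermediate
11 | {(1S,3S)-3-({[tert-butyl(diphenyl)silyl]oxy}methyl)-2,2-dimethyl-1-[(2Z)-3-(trimethylsilyl)prop-2-en-1-yl]cyclopropyl}methanol | OC[C@@]1(C/C=C\[Si](C)(C)C)[C@@H](CO[Si](c2ccccc2)(c2ccccc2)C(C)(C)C)C1(C)C | intermediate
12 | {(1S,3S)-3-({[tert-butyl(diphenyl)silyl]oxy}methyl)-2,2-dimethyl-1-[(2Z)-3-(trimethylsilyl)prop-2-en-1-yl]cyclopropyl}methyl methanesulfonate | CS(=O)(=O)OC[C@@]1(C/C=C\[Si](C)(C)C)[C@@H](CO[Si](c2ccccc2)(c2ccccc2)C(C)(C)C)C1(C)C | intermediate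
13 | tert-butyl{[(1R)-2,2-dimethyl-6-methylidenecyclohex-3-en-1-yl]methoxy}diphenylsilane | C=C1CC=CC(C)(C)[C@@H]1CO[Si](c1ccccc1)(c1ccccc1)C(C)(C)C | intermediate
14 | [(1R)-2,2-dimethyl-6-methylidenecyclohex-3-en-1-yl]methanol | C=C1CC=CC(C)(C)[C@@H]1CO | intermediate
15 | (1R)-2,2-dimethyl-6-methylidenecyclohex-3-ene-1-carbaldehyde | C=C1CC=CC(C)(C)[C@@H]1C=O | intermediate
16 | 1,4-dioxaspiro[4.5]decane-8-carbaldehyde | O=CC1CCC2(CC1)OCCO2 | starting material
17 | 8-ethynyl-1,4-dioxaspiro[4.5]decane | C#CC1CCC2(CC1)OCCO2 | intermediate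
18 | [(1E)-2-(1,4-dioxaspiro[4.5]decan-8-yl)prop-1-en-1-yl]dimethylalumane | C[Al](C)/C=C(\C)C1CCC2(CC1)OCCO2 | intermediate
19 | 8-[(1E)-1-iodoprop-1-en-2-yl]-1,4-dioxaspiro[4.5]decane | I/C=C(\C)C1CCC2(CC1)OCCO2 | intermediate
20 | 4-[(1E)-1-iodoprop-1-en-2-yl]cyclohexan-1-one | I/C=C(\C)C1CCC(=O)CC1 | intermediate
21 | trimethyl({(4S)-4-[(1E)-1-iodoprop-1-en-2-yl]cyclohex-1-en-1-yl}oxy)silane | I/C=C(\C)[C@H]1CCC(O[Si](C)(C)C)=CC1 | intermediate
22 | (2R,4S)-2-bromo-4-[(1E)-1-iodoprop-1-en-2-yl]cyclohexan-1-one (trans, axial Br) | I/C=C(\C)[C@H]1CCC(=O)[C@H](Br)C1 | intermediate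
23 | (2S,4S)-2-bromo-4-[(1E)-1-iodoprop-1-en-2-yl]cyclohexan-1-one (cis, equatorial Br) | I/C=C(\C)[C@H]1CCC(=O)[C@@H](Br)C1 | intermediate
24 | (1R,2S,4S)-2-bromo-4-[(1E)-1-iodoprop-1-en-2-yl]-1-methylcyclohexan-1-ol | I/C=C(\C)[C@H]1CC[C@@](C)(O)[C@@H](Br)C1 | intermediate
25 | (1R,2E)-3-[(1S,3S,4R)-3-bromo-4-hydroxy-4-methylcyclohexyl]-1-[(1R)-2,2-dimethyl-6-methylidenecyclohex-3-en-1-yl]but-2-en-1-ol | C=C1CC=CC(C)(C)[C@@H]1[C@H](O)/C=C(\C)[C@H]1CC[C@@](C)(O)[C@@H](Br)C1 | target

**Step count and risks**

Total steps: 18. Longest linear sequence: 12 (steps 1–11 and 18); the ring B branch is steps 12–17.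

Steps most likely to fail:

1. Step 9 (proposed new method). Possible failures are diversion of the cyclopropylcarbinyl cation before ring opening (ring expansion to cyclobutyl products, internal return, capture by the neighbouring silyl ether oxygen) and proton loss from the tertiary cation before the vinylsilane closes. Fallback with known reactions in two stages: from 11, Me3SiBr with catalytic ZnBr2 (CH2Cl2, −20 °C) would effect the Julia-type cyclopropylcarbinyl-to-homoallyl rearrangement under thermodynamic bromide capture to give tert-butyl{[(2S,5Z)-2-(2-bromopropan-2-yl)-3-methylidene-6-(trimethylsilyl)hex-5-en-1-yl]oxy}diphenylsilane F1. AgOTf with 2,6-di-tert-butylpyridine (CH2Cl2, −60 °C) would then ionise the tertiary bromide and close ring A by the established cation–vinylsilane cyclisation, rejoining the route at 13.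

2. Step 5. Possible failures are insufficient enantiofacial discrimination and slow carbene transfer to the hindered tetrasubstituted alkene, with carbene dimerisation competing. Fallback: from 7, Rh2(OAc)4 in CH2Cl2 would give racemic 6,6-dimethyl-5-[3-(trimethylsilyl)prop-2-yn-1-yl]-3-oxabicyclo[3.1.0]hexan-2-one F2, which would be resolved by preparative chromatography on a chiral stationary phase; the (1S,5S) enantiomer rejoins the route as 8.

3. Step 18. Possible failures are poor or inverted facial selectivity at the aldehyde, epimerisation or double-bond migration of the β,γ-unsaturated aldehyde, and reduction of the C–Br bond by divalent chromium. Fallback by oxidation and reagent-controlled reduction: from 15 and 24 the coupling is run as before and the carbinol mixture, which contains (1S,2E)-3-[(1S,3S,4R)-3-bromo-4-hydroxy-4-methylcyclohexyl]-1-[(1R)-2,2-dimethyl-6-methylidenecyclohex-3-en-1-yl]but-2-en-1-ol F3, is oxidised (Dess–Martin periodinane, NaHCO3, CH2Cl2, 0 °C) to (2E)-3-[(1S,3S,4R)-3-bromo-4-hydroxy-4-methylcyclohexyl]-1-[(1R)-2,2-dimethyl-6-methylidenecyclohex-3-en-1-yl]but-2-en-1-one F4. Corey–Bakshi–Shibata reduction (2-methyl-CBS-oxazaborolidine as the enantiomer giving the (R)-carbinol, catecholborane, toluene, −78 °C, the α-branched ring carbon acting as the large group) should then deliver hydride under reagent control and return 25.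

Further compounds
F1 | step 9 | tert-butyl{[(2S,5Z)-2-(2-bromopropan-2-yl)-3-methylidene-6-(trimethylsilyl)hex-5-en-1-yl]oxy}diphenylsilane | C=C(C/C=C\[Si](C)(C)C)[C@@H](CO[Si](c1ccccc1)(c1ccccc1)C(C)(C)C)C(C)(C)Br
F2 | step 5 | racemic 6,6-dimethyl-5-[3-(trimethylsilyl)prop-2-yn-1-yl]-3-oxabicyclo[3.1.0]hexan-2-one | O=C1OCC2(CC#C[Si](C)(C)C)C1C2(C)C
F3 | step 18 | (1S,2E)-3-[(1S,3S,4R)-3-bromo-4-hydroxy-4-methylcyclohexyl]-1-[(1R)-2,2-dimethyl-6-methylidenecyclohex-3-en-1-yl]but-2-en-1-ol | C=C1CC=CC(C)(C)[C@@H]1[C@@H](O)/C=C(\C)[C@H]1CC[C@@](C)(O)[C@@H](Br)C1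
F4 | step 18 | (2E)-3-[(1S,3S,4R)-3-bromo-4-hydroxy-4-methylcyclohexyl]-1-[(1R)-2,2-dimethyl-6-methylidenecyclohex-3-en-1-yl]but-2-en-1-one | C=C1CC=CC(C)(C)[C@@H]1C(=O)/C=C(\C)[C@H]1CC[C@@](C)(O)[C@@H](Br)C1
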